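**Retrosynthetic overview**
1. Target ⇒ phenol silyl ether cleavage ⇐ epoxidation of the cyclopentene directed by the C-10 hydroxyl ⇐ palladium-catalysed carbonylative esterification of the secondary C-8 hydroxyl of a trans-fused guai-3-ene-8β,10α-diol with an O-silylated 4-iodoguaiacol (from catechol).
2. Diol ⇒ hydroxyl-directed anti reduction of a β-hydroxy cycloheptanone (sets C-8).
3. Cycloheptanone ⇒ key one-carbon ring expansion: scandium-catalysed insertion of 1-diazo-2-methylpropane into the C-8/C-6 bond of a trans-hydrindane β-hydroxy cyclohexanone (1,2-shift of C-6), which makes the seven-membered ring and brings in C-7 with its isopropyl group.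
4. β-Hydroxy cyclohexanone ⇒ trans-hydrindenone by dehydrogenation, axial MeLi addition (sets C-10) and hydroboration–oxidation.
5. trans-Hydrindenone ⇒ cyclohex-2-enone by rhodium-catalysed asymmetric 1,4-addition/enolate allylation (sets C-5, C-1) and ring-closing metathesis; ring order: six-membered ring (bought), cyclopentene, cycloheptane (by expansion), oxirane.

Convention and assumption: atom labels C-1 to C-15 follow guaiane numbering (C-1/C-5 ring fusion, methyls on C-4 and C-10, isopropyl on C-7, ester oxygen on C-8), α is the face of H-1 and β the face of H-5; solutions of 2, MeLi and n-BuLi are taken as purchasable.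

**Step 1**
Reactants: 1 cyclohex-2-en-1-one; 2 isopropenylmagnesium bromide; 3 allyl bromide
Product: 6 (2R,3S)-2-(prop-2-en-1-yl)-3-(prop-1-en-2-yl)cyclohexan-1-one, via boron enolate 4 (not isolated), via lithium enolate 5 (not isolated)
Conditions: 2, B-bromo-9-BBN, THF–hexane, −78 → 0 °C, solvent changed to PhMe; then 1, [Rh(OMe)(cod)]2 (1.5 mol %), (S)-BINAP (3.3 mol %), 80 °C; then n-BuLi, THF, −78 °C; 3, −78 → 0 °C
Reagents that add atoms: B-bromo-9-borabicyclo[3.3.1]nonane, BrB1C2CCCC1CCC2; n-butyllithium, [Li]CCCC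
Why: Rhodium/(S)-BINAP-catalysed asymmetric 1,4-addition of the B-alkenyl-9-BBN reagent (Hayashi-type, here with an alkenyl instead of an aryl group) sets C-5 under catalyst control and gives the regiodefined boron enolate, whose lithium enolate is allylated trans to the new substituent, setting C-1 (three-component conjugate addition–enolate alkylation).

**Step 2**
Reactants: 6 (2R,3S)-2-(prop-2-en-1-yl)-3-(prop-1-en-2-yl)cyclohexan-1-one
Product: 7 (3aR,7aS)-1-methyl-3,3a,5,6,7,7a-hexahydro-4H-inden-4-one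
Conditions: second-generation Grubbs catalyst (3 mol %), CH2Cl2 (0.01 M), 40 °C
Reagents that add atoms: none
Why: Ring-closing olefin metathesis of the allyl and isopropenyl groups closes the trisubstituted cyclopentene without touching C-1 or C-5, so the trans ring fusion of 6 is carried over.

**Step 3**
Reactants: 7 (3aR,7aS)-1-methyl-3,3a,5,6,7,7a-hexahydro-4H-inden-4-one
Product: 9 (3aR,7aS)-1-methyl-3,3a,7,7a-tetrahydro-4H-inden-4-one, via lithium enolate 8 (not isolated)
Conditions: LiN(iPr)2, THF, −78 °C; then N-tert-butylbenzenesulfinimidoyl chloride, −78 °C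
Reagents that add atoms: lithium diisopropylamide, [Li]N(C(C)C)C(C)C
Why: Kinetic deprotonation at the unhindered C-9 methylene (not at the ring-fusion C-1) followed by Mukaiyama dehydrogenation of the enolate gives the enone in one flask without epimerising C-1.

**Step 4**
Reactants: 9 (3aR,7aS)-1-methyl-3,3a,7,7a-tetrahydro-4H-inden-4-one
Product: 10 (3aR,4R,7aS)-1,4-dimethyl-3a,4,7,7a-tetrahydro-3H-inden-4-ol
Conditions: MeLi, Et2O, −78 °C; H2O
Reagents that add atoms: methyllithium, [Li]C
Why: 1,2-Addition of methyllithium to the rigid trans-fused cyclohexenone follows the axial trajectory anti to the pseudoaxial H-1, which puts the methyl on the β face and the C-10 hydroxyl on the α face (cis to H-1) as in the target.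

**Step 5**
Reactants: 10 (3aR,4R,7aS)-1,4-dimethyl-3a,4,7,7a-tetrahydro-3H-inden-4-ol
Product: 12 (3aR,4R,6R,7aS)-1,4-dimethyl-3a,4,5,6,7,7a-hexahydro-3H-indene-4,6-diol, via boronate 11 (not isolated)
Conditions: catecholborane (3 equiv), RhCl(PPh3)3 (3 mol %), THF, 0 → 25 °C; then NaOH, H2O2, 0 °C
Reagents that add atoms: catecholborane, B1Oc2ccccc2O1; hydrogen peroxide, OO
Why: Rhodium-catalysed hydroboration touches only the 1,2-disubstituted ring alkene (the trisubstituted cyclopentene is inert under these conditions) and puts boron on C-8, remote from the quaternary carbinol carbon and anti to the axial C-10 methyl, and oxidation gives the 1,3-diol whose C-8 configuration (drawn for the expected major epimer) is erased in step 6.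

**Step 6**
Reactants: 12 (3aR,4R,6R,7aS)-1,4-dimethyl-3a,4,5,6,7,7a-hexahydro-3H-indene-4,6-diol
Product: 13 (3aS,7R,7aR)-7-hydroxy-3,7-dimethyl-1,3a,4,6,7,7a-hexahydro-5H-inden-5-one
Conditions: Pr4N[RuO4] (5 mol %), N-methylmorpholine N-oxide, 4 Å MS, CH2Cl2, 0 °C
Reagents that add atoms: none
Why: Ley–Griffith oxidation converts the secondary alcohol into the ketone under neutral conditions that spare the tertiary alcohol, the sensitive β-hydroxy ketone and the alkene.

**Step 7**
Reactants: 14 2-methylpropanal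
Product: 15 (2-methylpropylidene)hydrazine
Conditions: N2H4·H2O (5 equiv), EtOH, 0 °C; extractive work-up, used at once
Reagents that add atoms: hydrazine, NN
Why: Hydrazone condensation with excess hydrazine (to suppress azine formation) gives the N-unsubstituted hydrazone that serves as precursor of the non-stabilised diazoalkane.

**Step 8**
Reactants: 13 (3aS,7R,7aR)-7-hydroxy-3,7-dimethyl-1,3a,4,6,7,7a-hexahydro-5H-inden-5-one; 15 (2-methylpropylidene)hydrazine
Product: 17 (3aR,4R,7R,8aS)-4-hydroxy-1,4-dimethyl-7-(propan-2-yl)-3,3a,4,7,8,8a-hexahydroazulen-6(5H)-one, via 1-diazo-2-methylpropane 16 (not isolated)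
Conditions: 15, MnO2, CH2Cl2, −20 °C, cold filtration; filtrate added to 13, Sc(OTf)3 (10 mol %), PhMe, −78 → −40 °C
Reagents that add atoms: none
Why: Proposed new method: hydroxyl-directed Sc(OTf)3-catalysed insertion of the secondary-alkyl diazomethane 16 into the C-8/C-6 bond of a free β-hydroxy cyclohexanone (a Tiffeneau–Demjanov-type 1,2-shift whose closest precedent is the Sc(OTf)3-catalysed homologation of simple cycloalkanones with aryl- and alkyl-diazomethanes), in which chelation of scandium by the C-8 carbonyl and the C-10 hydroxyl activates the ketone and makes C-9 (neopentyl, inside the chelate ring, β to the metal-bound oxygen) a poor migrating group so that C-6 migrates, while the axial C-10 methyl forces the diazo carbon onto the α (equatorial) face and, with N2 antiperiplanar to C-6 and the isopropyl group turned away from the chelate and from the ring, migration with inversion at the diazo carbon gives the 7R (β-isopropyl) ketone.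

**Step 9**
Reactants: 17 (3aR,4R,7R,8aS)-4-hydroxy-1,4-dimethyl-7-(propan-2-yl)-3,3a,4,7,8,8a-hexahydroazulen-6(5H)-one
Product: 18 (3aR,4R,6R,7R,8aS)-1,4-dimethyl-7-(propan-2-yl)-3,3a,4,5,6,7,8,8a-octahydroazulene-4,6-diol
Conditions: Me4N[BH(OAc)3], MeCN–AcOH (1:1), −25 °C
Reagents that add atoms: none
Why: Evans–Saksena reduction, in which the tertiary C-10 hydroxyl binds the acetoxyborohydride and delivers hydride to the α face of the C-8 ketone (also the face anti to the β-isopropyl group), gives the anti-1,3-diol with the C-8 hydroxyl β.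

**Step 10**
Reactants: 19 benzene-1,2-diol (catechol)
Product: 20 2-methoxyphenol
Conditions: MeI (1.0 equiv), K2CO3 (1.0 equiv), acetone, 56 °C; distillation
Reagents that add atoms: iodomethane, CI
Why: Williamson mono-O-methylation with one equivalent of methyl iodide, the product being separated from catechol and the dimethyl ether by distillation.

**Step 11**
Reactants: 20 2-methoxyphenol
Product: 22 tert-butyl(4-iodo-2-methoxyphenoxy)dimethylsilane, via 4-iodo-2-methoxyphenol 21 (not isolated)
Conditions: N-iodosuccinimide, CF3CO2H (10 mol %), MeCN, 0 → 25 °C; then imidazole, TBSCl, 25 °C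
Reagents that add atoms: N-iodosuccinimide, O=C1CCC(=O)N1I; tert-butyldimethylsilyl chloride, CC(C)(C)[Si](C)(C)Cl
Why: Electrophilic aromatic iodination goes para to the free hydroxyl (the stronger donor) and the phenol is then silylated in the same flask to mask it for the palladium step.

**Step 12**
Reactants: 18 (3aR,4R,6R,7R,8aS)-1,4-dimethyl-7-(propan-2-yl)-3,3a,4,5,6,7,8,8a-octahydroazulene-4,6-diol; 22 tert-butyl(4-iodo-2-methoxyphenoxy)dimethylsilane
Product: 23 (3aR,4R,6R,7R,8aS)-4-hydroxy-1,4-dimethyl-7-(propan-2-yl)-3,3a,4,5,6,7,8,8a-octahydroazulen-6-yl 4-[(tert-butyldimethylsilyl)oxy]-3-methoxybenzoate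
Conditions: 22 (1.5 equiv), CO (1 atm), Pd(OAc)2 (5 mol %), Xantphos (6 mol %), Et3N, DMAP (20 mol %), PhMe, 80 °C
Reagents that add atoms: carbon monoxide, [C-]#[O+]
Why: Palladium-catalysed alkoxycarbonylation (oxidative addition of the aryl iodide, CO insertion, acyl transfer through the acylpyridinium of DMAP) acylates only the secondary C-8 hydroxyl because the tertiary C-10 hydroxyl is too hindered, and no stereocentre is touched.

**Step 13**
Reactants: 23 (3aR,4R,6R,7R,8aS)-4-hydroxy-1,4-dimethyl-7-(propan-2-yl)-3,3a,4,5,6,7,8,8a-octahydroazulen-6-yl 4-[(tert-butyldimethylsilyl)oxy]-3-methoxybenzoate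
Product: 24 (1R,3R,4S,5S,7R,8R,10R)-3,4-epoxy-10-hydroxyguaian-8-yl 4-[(tert-butyldimethylsilyl)oxy]-3-methoxybenzoate
Conditions: VO(acac)2 (5 mol %), t-BuOOH, PhMe, 25 → 40 °C
Reagents that add atoms: tert-butyl hydroperoxide, CC(C)(C)OO
Why: Hydroxyl-directed epoxidation, in which the vanadium alkoxide of the α-oriented tertiary C-10 hydroxyl (bishomoallylic to C-3/C-4) delivers the peroxide oxygen to the α face of the cyclopentene, sets C-3 and C-4.

**Step 14**
Reactants: 24 (1R,3R,4S,5S,7R,8R,10R)-3,4-epoxy-10-hydroxyguaian-8-yl 4-[(tert-butyldimethylsilyl)oxy]-3-methoxybenzoate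
Product: 25 (1R,3R,4S,5S,7R,8R,10R)-3,4-epoxy-10-hydroxyguaian-8-yl 4-hydroxy-3-methoxybenzoate (CNP0136245.2)
Conditions: Bu4NF, AcOH, THF, 0 °C
Reagents that add atoms: none
Why: Fluoride-mediated desilylation cleaves the aryl silyl ether selectively, and the acetic acid buffer keeps the phenoxide from attacking the ester or the epoxide.

**Compound list**
1 | cyclohex-2-en-1-one | O=C1C=CCCC1 | starting material
2 | isopropenylmagnesium bromide | CC(=C)[Mg]Br | starting material
3 | allyl bromide (3-bromoprop-1-ene) | C=CCBr | starting material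
4 | (S)-9-{[3-(prop-1-en-2-yl)cyclohex-1-en-1-yl]oxy}-9-borabicyclo[3.3.1]nonane | C=C(C)[C@@H]1C=C(OB2C3CCCC2CCC3)CCC1 | intermediate
5 | lithium (S)-3-(prop-1-en-2-yl)cyclohex-1-en-1-olate | C=C(C)[C@@H]1C=C(O[Li])CCC1 | intermediate
6 | (2R,3S)-2-(prop-2-en-1-yl)-3-(prop-1-en-2-yl)cyclohexan-1-one (trans) | C=CC[C@H]1C(=O)CCC[C@@H]1C(C)=C | intermediate
7 | (3aR,7aS)-1-methyl-3,3a,5,6,7,7a-hexahydro-4H-inden-4-one (trans-fused) | O=C1CCC[C@@H]2C(C)=CC[C@@H]12 | intermediate
8 | lithium (3aR,7aS)-1-methyl-3a,6,7,7a-tetrahydro-3H-inden-4-olate | [Li]OC1=CCC[C@@H]2C(C)=CC[C@@H]12 | intermediate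
9 | (3aR,7aS)-1-methyl-3,3a,7,7a-tetrahydro-4H-inden-4-one | O=C1C=CC[C@@H]2C(C)=CC[C@@H]12 | intermediate
10 | (3aR,4R,7aS)-1,4-dimethyl-3a,4,7,7a-tetrahydro-3H-inden-4-ol (hydroxyl cis to the adjacent ring-fusion H) | C1=C[C@@](C)(O)[C@@H]2CC=C(C)[C@H]2C1 | intermediate
11 | 2-[(3aR,4R,6R,7aS)-4-(1,3,2-benzodioxaborol-2-yloxy)-1,4-dimethyl-3a,4,5,6,7,7a-hexahydro-3H-inden-6-yl]-1,3,2-benzodioxaborole | B1(Oc2ccccc2O1)[C@H]1C[C@@](C)(OB2Oc3ccccc3O2)[C@@H]2CC=C(C)[C@H]2C1 | intermediate
12 | (3aR,4R,6R,7aS)-1,4-dimethyl-3a,4,5,6,7,7a-hexahydro-3H-indene-4,6-diol (major C-6 epimer drawn) | O[C@H]1C[C@@](C)(O)[C@@H]2CC=C(C)[C@H]2C1 | intermediate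
13 | (3aS,7R,7aR)-7-hydroxy-3,7-dimethyl-1,3a,4,6,7,7a-hexahydro-5H-inden-5-one | O=C1C[C@@](C)(O)[C@@H]2CC=C(C)[C@H]2C1 | intermediate
14 | 2-methylpropanal | CC(C)C=O | starting material
15 | (2-methylpropylidene)hydrazine | CC(C)C=NN | intermediate
16 | 1-diazo-2-methylpropane | CC(C)C=[N+]=[N-] | intermediate
17 | (3aR,4R,7R,8aS)-4-hydroxy-1,4-dimethyl-7-(propan-2-yl)-3,3a,4,7,8,8a-hexahydroazulen-6(5H)-one | O=C1C[C@@](C)(O)[C@@H]2CC=C(C)[C@H]2C[C@@H]1C(C)C | intermediate
18 | (3aR,4R,6R,7R,8aS)-1,4-dimethyl-7-(propan-2-yl)-3,3a,4,5,6,7,8,8a-octahydroazulene-4,6-diol | O[C@@H]1C[C@@](C)(O)[C@@H]2CC=C(C)[C@H]2C[C@@H]1C(C)C | intermediate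
19 | benzene-1,2-diol (catechol) | Oc1ccccc1O | starting material
20 | 2-methoxyphenol | COc1ccccc1O | intermediate
21 | 4-iodo-2-methoxyphenol | COc1cc(I)ccc1O | intermediate
22 | tert-butyl(4-iodo-2-methoxyphenoxy)dimethylsilane | COc1cc(I)ccc1O[Si](C)(C)C(C)(C)C | intermediate
23 | (3aR,4R,6R,7R,8aS)-4-hydroxy-1,4-dimethyl-7-(propan-2-yl)-3,3a,4,5,6,7,8,8a-octahydroazulen-6-yl 4-[(tert-butyldimethylsilyl)oxy]-3-methoxybenzoate | COc1cc(C(=O)O[C@@H]2C[C@@](C)(O)[C@@H]3CC=C(C)[C@H]3C[C@@H]2C(C)C)ccc1O[Si](C)(C)C(C)(C)C | intermediate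
24 | (1R,3R,4S,5S,7R,8R,10R)-3,4-epoxy-10-hydroxyguaian-8-yl 4-[(tert-butyldimethylsilyl)oxy]-3-methoxybenzoate | COc1cc(C(=O)O[C@@H]2C[C@@](C)(O)[C@@H]3C[C@H]4O[C@@]4(C)[C@H]3C[C@@H]2C(C)C)ccc1O[Si](C)(C)C(C)(C)C | intermediate
25 | (1R,3R,4S,5S,7R,8R,10R)-3,4-epoxy-10-hydroxyguaian-8-yl 4-hydroxy-3-methoxybenzoate (1αH,5βH; 3α,4α-epoxide; 7β-isopropyl; 8β-ester; 10α-OH) | COc1cc(C(=O)O[C@@H]2C[C@@](C)(O)[C@@H]3C[C@H]4O[C@@]4(C)[C@H]3C[C@@H]2C(C)C)ccc1O | target

**Step count and risks**
Total: 14 steps. Longest linear sequence: 11 steps (steps 1–6, 8, 9, 12, 13, 14 from cyclohex-2-en-1-one).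

Most likely to fail, step 8 (the proposed ring expansion). The free β-hydroxy ketone may dehydrate or undergo retro-aldol cleavage at scandium, C-9 may migrate in part, and the C-7 configuration rests on an untested model. The fallback uses known chemistry, sets out from 13 and returns at 17. Treatment of 13 with AlMe3 and TMSCHN2 (CH2Cl2, −78 → −20 °C), the established one-carbon homologation in which the less hindered C-6 methylene migrates, gives the α-silyl cycloheptanone F1. Work-up with K2CO3 in aqueous MeOH removes silicon to give the cycloheptanone F2. Condensation with Me2NNH2 gives the N,N-dimethylhydrazone F3. LiN(iPr)2 (2.2 equiv) metalates the less hindered C-7 side and 2-iodopropane gives the alkylated hydrazone F4. Two-phase hydrolysis with aqueous oxalic acid returns 17, the C-7 epimers being separated or equilibrated.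

Second, step 5 (rhodium-catalysed hydroboration). The ring alkene sits next to a quaternary centre and may react too slowly. The fallback sets out from 10 and returns at 12. VO(acac)2/t-BuOOH (CH2Cl2, 0 °C) epoxidises only the allylic ring alkene, on the face of the hydroxyl, to give the cis-epoxy alcohol F5. Cp2TiCl (from Cp2TiCl2 and Zn, trivalent titanium) in wet THF then opens the epoxide by homolysis of the C-9–O bond next to the carbinol carbon, and hydrogen-atom transfer to the C-9 radical gives diol 12. A hydride opening is not used there, because trans-diaxial attack would deliver hydride to C-8.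

Third, step 12 (carbonylative esterification). The C-8 hydroxyl is flanked by the isopropyl-bearing carbon and is the limiting nucleophile, and the aryl silyl ether is base-labile. The fallback sets out from 22 and returns at 23. Iodine–magnesium exchange (i-PrMgCl·LiCl, THF, −20 °C) and CO2 give 4-[(tert-butyldimethylsilyl)oxy]-3-methoxybenzoic acid F6. 2,4,6-Trichlorobenzoyl chloride and Et3N convert it into the Yamaguchi mixed anhydride F7, which acylates the C-8 hydroxyl of 18 in the presence of DMAP (PhMe, 25 °C) to give 23.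

**Further compounds**
F1 | step 8 | (3aR,4R,8aS)-4-hydroxy-1,4-dimethyl-7-(trimethylsilyl)-3,3a,4,7,8,8a-hexahydroazulen-6(5H)-one (C-7 epimers) | O=C1C[C@@](C)(O)[C@@H]2CC=C(C)[C@H]2CC1[Si](C)(C)C
F2 | step 8 | (3aR,4R,8aS)-4-hydroxy-1,4-dimethyl-3,3a,4,7,8,8a-hexahydroazulen-6(5H)-one | O=C1C[C@@](C)(O)[C@@H]2CC=C(C)[C@H]2CC1
F3 | step 8 | N,N-dimethylhydrazone of F2 | CN(C)N=C1C[C@@](C)(O)[C@@H]2CC=C(C)[C@H]2CC1
F4 | step 8 | N,N-dimethylhydrazone of 17 | CN(C)N=C1C[C@@](C)(O)[C@@H]2CC=C(C)[C@H]2C[C@@H]1C(C)C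
F5 | step 5 | (3aR,4S,5R,6R,7aS)-5,6-epoxy-1,4-dimethyl-3a,4,5,6,7,7a-hexahydro-3H-inden-4-ol (epoxide cis to the hydroxyl) | O1[C@H]2[C@@H]1[C@@](C)(O)[C@@H]1CC=C(C)[C@H]1C2
F6 | step 12 | 4-[(tert-butyldimethylsilyl)oxy]-3-methoxybenzoic acid | COc1cc(C(=O)O)ccc1O[Si](C)(C)C(C)(C)C
F7 | step 12 | 4-[(tert-butyldimethylsilyl)oxy]-3-methoxybenzoic 2,4,6-trichlorobenzoic anhydride | COc1cc(C(=O)OC(=O)c2c(Cl)cc(Cl)cc2Cl)ccc1O[Si](C)(C)C(C)(C)C
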